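**Retrosynthetic overview**
1. Rings A, B, C and the C2 stereocentre are bought: naringin (1) → (2S)-naringenin (2) → 7,4′-bis-TBS ether (3). No ring is constructed.
2. The fourth ring is bought as 4-(TBSO)benzyl alcohol (4) and converted to its methyl sulfide (5).
3. Key disconnection, C6–CH(benzyl): [2,3]-sigmatropic shift of the O5-aryloxysulfonium ylide from 3 + 5 gives 6. C6 is the only free ortho carbon of O5, so the shift is regiospecific. Raney Ni then removes sulfur (7).
4. Last disconnection, C3–OH: silyl enol ether 8 is oxidised anti to the C2 aryl group and desilylated to give the target (9).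

Assumption: naringin is taken as its natural 2S epimer (check the lot by chiral HPLC, since any 2R epimer carries through as ee loss), and alcohol 4 is a catalogue compound.

**Step 1**
Reactants: 1, naringin
Product: 2, (2S)-naringenin
Conditions: 1 M HCl, MeOH–H2O (1:1), 80 °C, 2–3 h; recrystallise from aq. EtOH
Reagents that add atoms: none
Why: Acid-catalysed glycoside hydrolysis cleaves the sugar acetal C–O bond only, so C2 is not involved and stays S.

**Step 2**
Reactants: 2, (2S)-naringenin
Product: 3, (2S)-7-(tert-butyldimethylsilyloxy)-2-[4-(tert-butyldimethylsilyloxy)phenyl]-5-hydroxychroman-4-one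
Conditions: TBSCl (2.3 equiv), imidazole, DMF, 0 °C → rt
Reagents that add atoms: TBSCl, CC(C)(C)[Si](C)(C)Cl
Why: Selective phenol silylation; the 5-OH is hydrogen-bonded to C4=O and does not react, and imidazole is too weak a base to open the flavanone to the chalcone.

**Step 3**
Reactants: 4, [4-(tert-butyldimethylsilyloxy)phenyl]methanol
Product: 5, tert-butyldimethyl{4-[(methylthio)methyl]phenoxy}silane
Conditions: MeSSMe (4 equiv), n-Bu3P (1.5 equiv), pyridine, rt
Reagents that add atoms: dimethyl disulfide, CSSC
Why: Hata thioetherification; the benzylic alkoxyphosphonium is displaced by MeS⁻ under neutral conditions, so the aryl silyl ether survives.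

**Step 4 (key step)**
Reactants: 3, bis-TBS naringenin; 5, benzyl methyl sulfide
Product: 6, (2S)-7-(TBSO)-2-[4-(TBSO)phenyl]-5-hydroxy-6-{[4-(TBSO)phenyl](methylthio)methyl}chroman-4-one, about 1:1 epimers at the CH(SMe) carbon
Conditions: 5 (1.3 equiv), NCS (1.25 equiv), CH2Cl2, −78 °C, 30 min; add 3, −78 → −40 °C; Et3N (3 equiv), −40 °C → rt
Reagents that add atoms: none beyond reactant 5 (NCS and Et3N leave no atoms)
Why: Gassman-type ortho-alkylation; the sulfonium from 5/NCS is captured by the 5-O, Et3N forms the benzylic ylide, and its [2,3]-sigmatropic shift makes the C6–C bond before tautomerisation back to the phenol. C2 is untouched and the new CH(SMe) centre is removed in step 5.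

**Step 5**
Reactants: 6
Product: 7, (2S)-6-[4-(TBSO)benzyl]-7-(TBSO)-2-[4-(TBSO)phenyl]-5-hydroxychroman-4-one
Conditions: Raney Ni (W-2, washed neutral, acetone-deactivated), THF–EtOH, rt, about 30 min
Reagents that add atoms: none
Why: Hydrogenolytic desulfurisation of the doubly benzylic C–S bond is fast at rt, while the chelated C4 ketone, the cyclic benzylic ether and the silyl ethers are left; both epimers of 6 converge on 7.

**Step 6**
Reactants: 7
Product: 8, (2S)-6-[4-(TBSO)benzyl]-7-(TBSO)-2-[4-(TBSO)phenyl]-4,5-bis(trimethylsilyloxy)-2H-chromene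
Conditions: TMSOTf (2.5 equiv), Et3N (4 equiv), CH2Cl2, −20 → 0 °C; pentane extraction, use crude, keep cold and dark
Reagents that add atoms: TMSOTf, C[Si](C)(C)OS(=O)(=O)C(F)(F)F
Why: Soft enolisation silylates the 5-OH and converts C4=O into the C3=C4 silyl enol ether without a free enolate, which avoids E1cB ring opening and keeps C2 intact.

**Step 7**
Reactants: 8
Product: 9, gericudranin E, (2R,3R)-3,5,7-trihydroxy-6-(4-hydroxybenzyl)-2-(4-hydroxyphenyl)chroman-4-one
Conditions: DMDO (1.1 equiv, acetone), CH2Cl2, −78 → −30 °C; concentrate; TBAF/AcOH (1:1, 8 equiv), THF, 0 °C → rt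
Reagents that add atoms: dimethyldioxirane, CC1(C)OO1
Why: Rubottom oxidation; DMDO epoxidises the enol ether anti to the C2 aryl group, giving the 2,3-trans C3–O bond (2R,3R; C2 keeps its geometry, the descriptor changes from S to R only through CIP priority), and buffered fluoride opens the silyloxy epoxide to the α-hydroxy ketone and removes all five silyl groups without base.

**Compound list**
1 | Naringin, (2S)-naringenin 7-O-[α-L-rhamnopyranosyl-(1→2)-β-D-glucopyranoside] | O=C1c2c(cc(O[C@@H]3O[C@H](CO)[C@@H](O)[C@H](O)[C@H]3O[C@@H]3O[C@@H](C)[C@H](O)[C@@H](O)[C@H]3O)cc2O)O[C@H](c2ccc(O)cc2)C1 | starting material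
2 | (2S)-Naringenin | O=C1c2c(cc(O)cc2O)O[C@H](c2ccc(O)cc2)C1 | intermediate
3 | (2S)-7,4′-Bis-O-TBS-naringenin | O=C1c2c(cc(O[Si](C)(C)C(C)(C)C)cc2O)O[C@H](c2ccc(O[Si](C)(C)C(C)(C)C)cc2)C1 | intermediate
4 | [4-(tert-Butyldimethylsilyloxy)phenyl]methanol | OCc1ccc(O[Si](C)(C)C(C)(C)C)cc1 | starting material
5 | tert-Butyldimethyl{4-[(methylthio)methyl]phenoxy}silane | CSCc1ccc(O[Si](C)(C)C(C)(C)C)cc1 | intermediate
6 | (2S)-6-{[4-(TBSO)phenyl](methylthio)methyl}-7,4′-bis-O-TBS-naringenin (epimer mixture at CH–S) | O=C1c2c(cc(O[Si](C)(C)C(C)(C)C)c(C(SC)c3ccc(O[Si](C)(C)C(C)(C)C)cc3)c2O)O[C@H](c2ccc(O[Si](C)(C)C(C)(C)C)cc2)C1 | intermediate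
7 | (2S)-6-[4-(TBSO)benzyl]-7,4′-bis-O-TBS-naringenin | O=C1c2c(cc(O[Si](C)(C)C(C)(C)C)c(Cc3ccc(O[Si](C)(C)C(C)(C)C)cc3)c2O)O[C@H](c2ccc(O[Si](C)(C)C(C)(C)C)cc2)C1 | intermediate
8 | (2S)-6-[4-(TBSO)benzyl]-7-(TBSO)-2-[4-(TBSO)phenyl]-4,5-bis(trimethylsilyloxy)-2H-chromene | C[Si](C)(C)OC1=C[C@@H](c2ccc(O[Si](C)(C)C(C)(C)C)cc2)Oc2cc(O[Si](C)(C)C(C)(C)C)c(Cc3ccc(O[Si](C)(C)C(C)(C)C)cc3)c(O[Si](C)(C)C)c12 | intermediate
9 | Gericudranin E | O=C1c2c(cc(O)c(Cc3ccc(O)cc3)c2O)O[C@H](c2ccc(O)cc2)[C@H]1O | target

**Totals**
Total steps: 7. Longest linear sequence: 6 (steps 1, 2, 4, 5, 6, 7).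

**Three steps most likely to fail**
1. Step 4. The chelated, hindered 5-OH may capture the sulfonium poorly, and the benzylic chlorosulfonium can divert to Pummerer products. Fallback: move the sulfonium anchor to O7 by selectively removing the labile 7-O-TBS of 3 and running the same [2,3] shift from the free 7-OH. The 5-OH chelate biases the shift toward C6, and the C8 isomer is separated.
2. Steps 6–7. Enolisation of the flavanone risks C2 erosion (retro-oxa-Michael or chromene ring opening) and incomplete trans selectivity. Fallback: buy C3 as well by running the same silylation, [2,3] shift, desulfurisation and desilylation on (2R,3R)-aromadendrin with its 3-OH silylated, so the flavanone is never enolised; the cost is a more expensive chiral starting material.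
3. Step 5. Raney Ni may over-reduce the C4 ketone or the benzylic C2–O1 bond, or strip the 7-O-silyl group. Fallback: replace surface hydrogenolysis with a radical chain C–S reduction (Bu3SnH, AIBN, toluene, 90 °C), which leaves the ketone, the cyclic ether and the silyl ethers alone.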